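**Retrosynthetic overview**
1. Target ⇐ enzymatic (S)-selective reduction of a 3-oxopentyl ketone; the C6 quaternary centre (CH2OH + chain) ⇐ spiro-epoxide of a bridging C6 ketone, opened to a radical and added to ethyl vinyl ketone.
2. Ring D (piperidine) and the C17 quaternary centre ⇐ deconjugative double Mannich annulation (MeNH2 + 2 CH2O) on a tricyclic β,γ-unsaturated C6 ketone (the new step).
3. Ring C (seven-membered) ⇐ allyl addition to the ring-A ketone, lactonisation onto the neighbouring ester, SmI2 acyl substitution (C6–C7 bond), dehydration to C10=C11.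
4. Rings A and B with C11/C12/C15/C17 ⇐ catalytic asymmetric endo Diels–Alder of cyclopentadiene with cyclopent-2-enone; the norbornene C=C is cleaved to the C15 ester and the C6 carboxyl.
5. Ring order: A and B (steps 1–2), then C (steps 3–6), then D (step 7).

Assumption: cyclopentadiene is cracked fresh from its commercial dimer.
Labels used in names: C1–C5 side chain (C3 = carbinol); C6 = quaternary carbon carrying C21H2OH; C7 = adjacent CH; C8, C9 = ring CH2; C10=C11 = alkene; C12 = ring-fusion CH; C13, C14 = cyclopentene CH2; C15 = CH–CO2Me (C22 = ester carbon); C16 = CH2; C17 = quaternary carbon; C18, C20 = N–CH2. Ring A = cyclopentene, ring B = ester-bearing cyclopentane, ring C = seven-membered ring, ring D = piperidine.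

**Step 1**
Reactants: 1 cyclopenta-1,3-diene; 2 cyclopent-2-en-1-one
Product: 3 endo adduct (1S,2R,6S,7R)-tricyclo[5.2.1.0^{2,6}]dec-8-en-3-one
Conditions: o-tolyl-oxazaborolidinium triflimide from diphenylprolinol (10 mol%; the antipode that gives 3, both are available from (S)- or (R)-proline), CH2Cl2, −78 °C
Reagents that add atoms: none
Why: Endo-selective Diels–Alder reaction under a chiral, metal-free oxazaborolidinium Lewis acid, in which the boron-bound enone is attacked on its unshielded face through the endo transition state, setting C11, C12, C15 and C17 in one event with ring A on the same side as the new alkene.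

**Step 2**
Reactants: 3 endo adduct
Product: 4 dimethyl (1S,3R,3aS,6aR)-4-oxooctahydropentalene-1,3-dicarboxylate
Conditions: O3, NaOH, MeOH/CH2Cl2, −78 °C
Reagents that add atoms: ozone [O-][O+]=O; methanol CO
Why: Ozonolysis in alkaline methanol (oxidative cleavage straight to methyl esters) converts both alkene carbons into esters without touching a stereocenter, so the C15 ester and the future C6 carbon stay cis to each other and to ring A.

**Step 3**
Reactants: 4 keto diester; 5 allylmagnesium bromide (CH2=CHCH2MgBr)
Product: 7 allyl lactone, via hydroxy diester 6 (not isolated)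
Conditions: CH2=CHCH2MgBr, THF, −78 °C to rt; aq NH4Cl
Reagents that add atoms: none
Why: Grignard 1,2-addition, far faster at the ketone than at the esters at −78 °C, takes place from the convex face of the cis-fused bicycle, so the new tertiary alkoxide at C10 points into the cup beside the C17 ester and closes the five-membered lactone (favoured over the bridged six-membered alternative), which also differentiates the two esters.

**Step 4**
Reactants: 7 allyl lactone
Product: 9 iodopropyl lactone, via alkylborane 8 (not isolated)
Conditions: 9-BBN, THF, 0 °C to rt; then NaOMe, I2, MeOH, 0 °C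
Reagents that add atoms: iodine II
Why: Anti-Markovnikov hydroboration of the terminal alkene followed by base-induced iodinolysis of the primary B–C bond (hydroboration–iodination) gives the primary iodide, while lactone and ester are inert to 9-BBN and no stereocenter is formed.

**Step 5**
Reactants: 9 iodopropyl lactone
Product: 10 bridged hemiketal
Conditions: SmI2 (2.5 equiv), Fe(dbm)3 (2 mol%), THF, −30 °C to rt
Reagents that add atoms: none
Why: SmI2-promoted intramolecular nucleophilic acyl substitution (samarium Barbier-type cyclisation) reduces the C–I bond and lets the carbanion equivalent attack the nearby lactone carbonyl in a seven-membered closure that stops at the hemiketal, whose C6 configuration is dictated by the oxygen bridge.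

**Step 6**
Reactants: 10 bridged hemiketal
Product: 12 tricyclic keto ester, via hydroxy ketone 11 (not isolated)
Conditions: TsOH·H2O (10 mol%), toluene, 80 °C
Reagents that add atoms: none
Why: Acid-catalysed E1 dehydration of the tertiary C10 alcohol exposed by ring-chain tautomerism gives the tetrasubstituted (Zaitsev) C10=C11 alkene, and any conjugated C11=C17 isomer formed under acid is equally usable next because both share the same dienol.

**Step 7**
Reactants: 12 tricyclic keto ester
Product: 14 tetracyclic amino ketone, via Mannich base 13 (not isolated)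
Conditions: MeNH2 (33% in EtOH), (CH2O)n, AcOH, 60 °C
Reagents that add atoms: methylamine CN; formaldehyde C=O
Why: Proposed new method: a deconjugative double Mannich ([3+3] aza-annulation) in which methylamine and formaldehyde first aminomethylate the unhindered C7 methylene (compound 13), after which the derived N-methyl-N-methyleneiminium ion is held over the cross-conjugated dienol and can only close a six-membered ring at the α-carbon C17 (not at the remote γ-carbon C10), from the convex face opposite the endo C15 ester, giving the quaternary bridgehead with C18 cis to H12 and, through the bicyclic constraint, the C7 configuration; the closest known reaction type is the Robinson–Schöpf-type double Mannich annulation of saturated cyclic ketones and β-keto esters to 3-azabicyclo[3.3.1]nonan-9-ones, which has not been shown to build an allylic all-carbon quaternary bridgehead through a dienol.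

**Step 8**
Reactants: 14 tetracyclic amino ketone
Product: 15 spiro-epoxide
Conditions: Me3S+ I−, KN(SiMe3)2, THF, −20 °C to rt
Reagents that add atoms: trimethylsulfonium iodide C[S+](C)C.[I-]
Why: Corey–Chaykovsky epoxidation, in which the small sulfonium ylide adds to the non-enolisable bridging ketone and closes the spiro-epoxide, whose configuration is irrelevant because C6 becomes a planar radical in the next step.

**Step 9**
Reactants: 15 spiro-epoxide; 16 pent-1-en-3-one (ethyl vinyl ketone)
Product: 17 keto alcohol
Conditions: Cp2TiCl2 (20 mol%), Zn (2 equiv), 2,4,6-collidine·HCl (3 equiv), THF, rt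
Reagents that add atoms: none
Why: Titanocene-mediated reductive epoxide opening with Giese addition (Nugent–RajanBabu type), in which Cp2TiCl (trivalent titanium) cleaves the epoxide to the tertiary C6 radical that cannot eliminate and adds to the enone on the face syn to the nitrogen bridge, the other face being shielded by the endo C15 ester and the C8 methylene, so the oxopentyl chain ends over the piperidine and CH2OH over the cycloheptene as in the target.

**Step 10**
Reactants: 17 keto alcohol
Product: 18 CNP0291564.1 (target)
Conditions: Prelog-selective ketoreductase (from a screening panel), NADP+ (cat.), i-PrOH, K2HPO4/KH2PO4 buffer pH 7, DMSO (10%), 30 °C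
Reagents that add atoms: none
Why: Biocatalytic asymmetric ketone reduction under reagent control, a Prelog-type enzyme delivering hydride to the face that gives the (S)-carbinol (large group CH2CH2R, small group ethyl) while the methyl ester, the amine and the tetrasubstituted alkene are untouched.

**Compound list**
1 | cyclopenta-1,3-diene | C1C=CC=C1 | starting material
2 | cyclopent-2-en-1-one | O=C1C=CCC1 | starting material
3 | (1S,2R,6S,7R)-tricyclo[5.2.1.0^{2,6}]dec-8-en-3-one (endo adduct) | O=C1CC[C@@H]2[C@H]1[C@H]3C[C@@H]2C=C3 | intermediate
4 | dimethyl (1S,3R,3aS,6aR)-4-oxooctahydropentalene-1,3-dicarboxylate (both esters and ring A on the same face of ring B) | O=C1CC[C@@H]2[C@H]1[C@H](C(=O)OC)C[C@@H]2C(=O)OC | intermediate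
5 | allylmagnesium bromide | C=CC[Mg]Br | starting material
6 | dimethyl 4-allyl-4-hydroxyoctahydropentalene-1,3-dicarboxylate (OH on the concave face, cis to both esters; other centres as in 4) | C=CC[C@]1(O)CC[C@@H]2[C@H]1[C@H](C(=O)OC)C[C@@H]2C(=O)OC | intermediate
7 | allyl lactone: five-membered lactone between the C10 oxygen and the C6 carboxyl on C17; allyl on C10 on the convex face; C15 methyl ester retained | C=CC[C@]12CC[C@@H]3[C@H]1[C@@H](C[C@@H]3C(=O)OC)C(=O)O2 | intermediate
8 | 9-BBN adduct of 7 (boron on the terminal carbon C7) | B1(CCC[C@]23CC[C@@H]4[C@H]2[C@@H](C[C@@H]4C(=O)OC)C(=O)O3)C5CCCC1CCC5 | intermediate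
9 | iodopropyl lactone (7 with allyl converted to 3-iodopropyl) | ICCC[C@]12CC[C@@H]3[C@H]1[C@@H](C[C@@H]3C(=O)OC)C(=O)O2 | intermediate
10 | bridged hemiketal: C6 carries OH and is joined to C10 through oxygen and through C7–C8–C9 (8-oxabicyclo[3.2.1]octane fused to rings A and B) | O[C@@]12CCC[C@]3(O1)CC[C@@H]4[C@H]3[C@H]2C[C@@H]4C(=O)OC | intermediate
11 | ring-opened tautomer of 10: C6 ketone, tertiary C10–OH | O=C1CCC[C@]2(O)CC[C@@H]3[C@H]2[C@H]1C[C@@H]3C(=O)OC | intermediate
12 | tricyclic keto ester: C6 ketone in ring C, C10=C11 alkene, H17 cis to H12, C15 methyl ester cis to C6 | O=C1CCCC2=C3[C@@H](CC2)[C@@H](C(=O)OC)C[C@H]31 | intermediate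
13 | 12 carrying CH2NHMe at C7 (mono-Mannich base) | O=C1[C@H](CNC)CCC2=C3[C@@H](CC2)[C@@H](C(=O)OC)C[C@H]31 | intermediate
14 | tetracyclic amino ketone (3-methyl-3-azabicyclo[4.3.1]decan-10-one core; C7, C12, C15, C17 arranged as in the target) | O=C1[C@H]2CCC3=C4[C@@H](CC3)[C@@H](C(=O)OC)C[C@]41CN(C)C2 | intermediate
15 | spiro-epoxide of 14 at C6 (epoxide CH2 syn to the nitrogen bridge) | C1O[C@]12[C@H]3CCC4=C5[C@@H](CC4)[C@@H](C(=O)OC)C[C@]52CN(C)C3 | intermediate
16 | pent-1-en-3-one (ethyl vinyl ketone) | C=CC(=O)CC | starting material
17 | keto alcohol: target with C3 as ketone (C6 S, C7 R, C12 S, C15 S, C17 S) | CCC(=O)CC[C@]1(CO)[C@H]2CCC3=C4[C@@H](CC3)[C@@H](C(=O)OC)C[C@]41CN(C)C2 | intermediate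
18 | CNP0291564.1: C6 bears CH2OH and the (3S)-3-hydroxypentyl chain; C3 S, C6 S, C7 R, C12 S, C15 S, C17 S | CC[C@H](O)CC[C@]1(CO)[C@H]2CCC3=C4[C@@H](CC3)[C@@H](C(=O)OC)C[C@]41CN(C)C2 | target

**Step count and risks**
Total steps: 10. Longest linear sequence: 10 (fully linear, no protecting groups).

Three steps most likely to fail:

Step 5 (SmI2 closure of ring C). The risks are simple deiodination or attack on the C15 ester. The fallback sets out from 7 and comes back at 10. Lactone 7 is opened with CH2=CHMgBr (1.05 equiv, THF, −78 °C) to the vinyl hemiketal F1. Ring C is then closed by ring-closing metathesis between the C6 vinyl and C10 allyl groups (second-generation Grubbs catalyst, RuCl2(CHPh)(PCy3)(1,3-dimesitylimidazolidin-2-ylidene), CH2Cl2, 40 °C) to give the bridged cycloheptene hemiketal F2. Hydrogenation of its C7=C8 bond (H2, Pd/C, EtOAc) gives 10.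

Step 7 (the proposed deconjugative double Mannich). The risks are attack at the γ-carbon C10 and double aminomethylation at C7. The fallback uses known chemistry, sets out from 12 and comes back at 14. The extended (thermodynamic) enolate of 12 is formed with KN(SiMe3)2 and trapped at the α-carbon C17 with monomeric formaldehyde from the convex face to give the hydroxymethyl ketone F3. Mesylation (MsCl, Et3N) gives the mesylate F4. The only remaining enolisable position, C7, is α-methylenated ((CH2O)n, N-methylanilinium trifluoroacetate, THF, reflux) to the methylene ketone F5. MeNH2 then adds to the enone (aza-Michael) and displaces the neopentyl mesylate intramolecularly, closing the piperidine to 14.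

Step 9 (radical epoxide opening and Giese addition). The risks are titanocene-mediated reduction or polymerisation of the enone and low face selectivity at C6. The fallback is polar, sets out from 14 and comes back at 17. Wittig reaction of 14 with Ph3P=CHOMe (from the phosphonium chloride and KN(SiMe3)2) gives the enol ether F6. Hydrolysis (2 M HCl, THF) gives the aldehyde F7. Base-catalysed Michael addition of its enolate to 16 (KOH cat., MeOH) gives the keto aldehyde F8, with the same face argument as in step 9, so it does not cure a face-selectivity failure. Selective aldehyde reduction with NaBH(OAc)3 gives 17.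

**Further compounds**
F1 | step 5 | vinyl hemiketal: C6 carries OH and vinyl and is bridged by oxygen to C10, which carries the allyl group | C=CC[C@]12CC[C@@H]3[C@H]1[C@@H](C[C@@H]3C(=O)OC)[C@](O)(C=C)O2
F2 | step 5 | bridged cycloheptene hemiketal (10 with a C7=C8 double bond) | O[C@@]12C=CC[C@]3(O1)CC[C@@H]4[C@H]3[C@H]2C[C@@H]4C(=O)OC
F3 | step 7 | hydroxymethyl ketone (12 with CH2OH at C17, cis to H12) | O=C1CCCC2=C3[C@@H](CC2)[C@@H](C(=O)OC)C[C@]31CO
F4 | step 7 | mesylate of F3 | O=C1CCCC2=C3[C@@H](CC2)[C@@H](C(=O)OC)C[C@]31COS(C)(=O)=O
F5 | step 7 | methylene ketone (F4 with an exocyclic CH2 at C7) | O=C1C(=C)CCC2=C3[C@@H](CC2)[C@@H](C(=O)OC)C[C@]31COS(C)(=O)=O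
F6 | step 9 | methyl enol ether at C6 (C6=CH–OMe, E/Z mixture) | COC=C1[C@H]2CCC3=C4[C@@H](CC3)[C@@H](C(=O)OC)C[C@]41CN(C)C2
F7 | step 9 | aldehyde (C6–H, C21 formyl; C6 epimerisable) | O=C[C@H]1[C@H]2CCC3=C4[C@@H](CC3)[C@@H](C(=O)OC)C[C@]41CN(C)C2
F8 | step 9 | keto aldehyde (C6 quaternary: formyl and 3-oxopentyl) | CCC(=O)CC[C@]1(C=O)[C@H]2CCC3=C4[C@@H](CC3)[C@@H](C(=O)OC)C[C@]41CN(C)C2
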